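**Plan**

1. Retrosynthesis: the C8 ester, the C11=C13 methylene and the lactone bond O6–C12 are removed first, then the C7–C11 bond (bromoacetate alkylation of a C7 β-keto ester).
2. Enabling feature: C3 (ketone), the cis C4=C5 bond and C6 (lactone oxygen) are four carbons of a six-membered, quinone-derived ring B that C2 and C7 complete. Joining C2 to C7 across the ten-membered ring C1–C10 gives a cis-fused bicyclo[4.4.0]decadiene whose ring A is C1, C2, C7, C8, C9, C10.
3. That bicycle is cut at C1–C2 and C7–C8 (Diels–Alder) into an allyl quinonecarboxylate (C2–C7 with C15) and a 1,2,4-tris(silyloxy)butadiene (C1, C10, C9, C8); the C10 methyl comes from addition to a ketone.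
4. Forward: the Diels–Alder reaction forms rings A and B together, reductive silylation turns ring B into a 1,4-bis(silyloxy)cyclohexa-1,3-diene, light cleaves C2–C7 and sets the ten-membered ring free, and the γ-lactone ring (O6–C12) closes afterwards.
5. Stereochemistry: C1/C8 cis from the diene geometry, absolute sense from a chiral Lewis acid; C10 from methyl addition anti to the C1 and C8 silyloxy groups; C7 from kinetic protonation and C6 from hydride addition on the ten-membered ring; the side-chain centre from (R)-2-methylbutanoic acid.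

Key step: step 12

Assumption: the target is taken as the open 3-keto-1,10-diol that is drawn; a ring–chain equilibrium with a 3,10-hemiketal, if it exists, is a property of the final compound only.
Numbering: germacranolide numbering (C1–C15) is used for all intermediates, the bicyclic ones included. TBS = tert-butyldimethylsilyl, TES = triethylsilyl, TMS = trimethylsilyl.

**Route**

Step 1
Reactants: 1 dimethyl 2,5-dihydroxyterephthalate
Product: 2 2,5-dihydroxy-4-(methoxycarbonyl)benzoic acid
Conditions: KOH (3.1 equiv), THF–H2O, 0 °C to rt; then 2 M HCl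
Reagents that add atoms: potassium hydroxide, [K+].[OH-]
Why: Partial saponification of a symmetric diester: after the bis-phenoxide has formed and the first ester is hydrolysed, the extra carboxylate charge retards attack on the second ester, so the half-ester should be the main product.

Step 2
Reactants: 2 2,5-dihydroxy-4-(methoxycarbonyl)benzoic acid
Product: 3 2,5-dihydroxy-4-(hydroxymethyl)benzoic acid
Conditions: LiBH4 (4 equiv), THF, 0 °C to 40 °C; then 1 M HCl
Reagents that add atoms: none
Why: Chemoselective borohydride reduction: LiBH4 reduces the salicylate-type ester (hydride delivered from the neighbouring aryloxyborohydride) while the carboxylate is inert.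

Step 3
Reactants: 3 2,5-dihydroxy-4-(hydroxymethyl)benzoic acid
Product: 4 allyl 2,5-dihydroxy-4-(hydroxymethyl)benzoate
Conditions: allyl bromide (1.1 equiv), NaHCO3 (1.5 equiv), DMF, rt to 40 °C
Reagents that add atoms: allyl bromide, C=CCBr
Why: Carboxylate O-alkylation (SN2): the weak base deprotonates only the carboxylic acid, so the phenols and the benzylic alcohol stay free.

Step 4
Reactants: 4 allyl 2,5-dihydroxy-4-(hydroxymethyl)benzoate
Product: 6 allyl 4-[(tert-butyldimethylsilyloxy)methyl]-2,5-dihydroxybenzoate, via tris-silyl ether 5 (not isolated)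
Conditions: TBSCl (3.3 equiv), imidazole, DMF, rt; then KHF2 (2.2 equiv), MeOH, rt
Reagents that add atoms: tert-butyldimethylsilyl chloride, CC(C)(C)[Si](C)(C)Cl
Why: Exhaustive silylation followed by selective desilylation: KHF2 in methanol cleaves phenolic but not alkyl TBS ethers, which leaves only the benzylic oxygen protected.

Step 5
Reactants: 7 1-(tert-butyldimethylsilyloxy)propan-2-one
Product: 10 (E)-1-(tert-butyldimethylsilyloxy)-4-(triethylsilyloxy)but-3-en-2-one, via kinetic lithium enolate 8 (not isolated), via lithium formyl enolate 9 (not isolated)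
Conditions: LiN(iPr)2 (1.05 equiv), THF, −78 °C; HCO2CH2CF3 (1.2 equiv), −78 °C; then TESCl (1.3 equiv), −78 to 0 °C
Reagents that add atoms: 2,2,2-trifluoroethyl formate, O=COCC(F)(F)F; chlorotriethylsilane, CC[Si](Cl)(CC)CC
Why: Kinetic enolisation occurs at the methyl group, away from the silyloxy-bearing carbon; Claisen-type C-formylation with the activated formate and O-silylation of the chelated enolate at the aldehyde-derived oxygen should give the vinylogous silyl ester, which settles as the E isomer.

Step 6
Reactants: 10 (E)-1-(tert-butyldimethylsilyloxy)-4-(triethylsilyloxy)but-3-en-2-one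
Product: 11 (1Z,3E)-1-(tert-butyldimethylsilyloxy)-4-(triethylsilyloxy)-2-(trimethylsilyloxy)buta-1,3-diene
Conditions: TMSOTf (1.2 equiv), Et3N (1.5 equiv), Et2O, 0 °C; used directly
Reagents that add atoms: trimethylsilyl triflate, C[Si](C)(C)OS(=O)(=O)C(F)(F)F
Why: Soft enolisation (silyl triflate and amine) of the α-silyloxy ketone toward its only α-CH2 gives the Z enol silane with the two oxygens cis, as is usual for α-oxygenated ketones.

Step 7
Reactants: 6 allyl 4-[(tert-butyldimethylsilyloxy)methyl]-2,5-dihydroxybenzoate; 11 (1Z,3E)-tris(silyloxy)diene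
Product: 13 cis-fused Diels–Alder adduct (ring B ene-1,4-dione; C9=C10 TMS enol ether; allyl ester on C7), via quinone 12 (not isolated)
Conditions: Ag2O (2 equiv), MgSO4, CH2Cl2, rt, filtered under argon; filtrate added to Sm(OTf)3 (10 mol %), Ph-pybox (12 mol %, the antipode that leads to 13), 4 Å MS, CH2Cl2, −78 °C; then 11 (1.3 equiv)
Reagents that add atoms: none
Why: Ag2O oxidises the hydroquinone to the quinone, which should undergo a normal-demand Diels–Alder reaction at its ester-bearing C2=C7 bond: the most nucleophilic diene terminus C1 bonds to C2, the (1Z,3E) geometry holds both terminal oxygens outside so that suprafacial addition sets the C1 and C8 oxygens cis, endo approach of the quinone ring gives the cis-fused adduct, and the Sm(OTf)3–pybox complex, chelated by the C6 carbonyl and the ester carbonyl, selects the enantioface (asymmetric Lewis acid catalysis).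

Step 8
Reactants: 13 cis-fused Diels–Alder adduct
Product: 14 bicyclic 3,6-bis(tert-butyldimethylsilyloxy)-3,5-diene (C9=C10 TMS enol ether retained)
Conditions: activated Zn dust (5 equiv), TBSCl (3 equiv), Et3N, DMF, 0 °C to rt, under argon
Reagents that add atoms: tert-butyldimethylsilyl chloride, CC(C)(C)[Si](C)(C)Cl
Why: Dissolving-metal reductive silylation: zinc transfers two electrons to the ene-1,4-dione and the dienediolate is trapped on both oxygens, which gives the 1,4-bis(silyloxy)cyclohexa-1,3-diene without touching C2 or C7, so the cis ring fusion is kept.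

Step 9
Reactants: 14 bicyclic bis(silyloxy)diene with C9=C10 TMS enol ether
Product: 15 bicyclic C10 ketone
Conditions: Bu4NF (1.05 equiv), AcOH (1.2 equiv), THF, −78 °C
Reagents that add atoms: none
Why: Fluoride cleavage of a silyl enol ether: the TMS enol ether reacts far faster than the TBS dienol ethers and the alkyl silyl ethers, and acetic acid protonates the enolate at once, so neither β-elimination of the C8 silyloxy group nor epimerisation at C1 should follow.

Step 10
Reactants: 15 bicyclic C10 ketone
Product: 16 bicyclic C10 tertiary alcohol (C10 methyl; OH cis to the C1 and C8 oxygens)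
Conditions: MeLi (1.5 equiv), CeCl3 (1.6 equiv, anhydrous), THF, −78 °C; aq. NH4Cl
Reagents that add atoms: methyllithium, [Li]C
Why: Organocerium 1,2-addition (non-basic and ketone-selective over the hindered allyl ester): in either chair of ring A the carbonyl face syn to the C1 and C8 silyloxy groups is blocked by an axial silyloxy group, so methyl should enter anti to both and leave the new hydroxyl cis to the C1 and C8 oxygens, as in the target.

Step 11
Reactants: 16 bicyclic C10 tertiary alcohol
Product: 17 bicyclic C10 triethylsilyl ether (precursor of the ring opening)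
Conditions: TESOTf (1.5 equiv), 2,6-lutidine (3 equiv), CH2Cl2, −78 to 0 °C
Reagents that add atoms: triethylsilyl triflate, CC[Si](CC)(CC)OS(=O)(=O)C(F)(F)F
Why: Silyl triflate silylation of a tertiary alcohol; the ether keeps the C10 oxygen from adding across the ring to the C3 and C6 carbonyls that appear after the ring opening.

Step 12
Reactants: 17 cis-fused bicyclic 3,6-bis(silyloxy)-3,5-diene
Product: 18 ten-membered 2,4,6-triene (C2=C3 and C6=C7 silyl enol ethers; cis C4=C5), kept in solution at −78 °C and used at once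
Conditions: hν (300 nm lamps, Pyrex), degassed pentane–Et2O, −78 °C
Reagents that add atoms: none
Why: Excitation of the 1,4-bis(silyloxy)cyclohexa-1,3-diene (C3=C4–C5=C6, the only chromophore expected to absorb above 290 nm) triggers a conrotatory 6π electrocyclic ring opening that breaks the C2–C7 σ bond and gives the C2=C3, C4=C5, C6=C7 triene. The closest known reaction type is the photochemical cyclohexa-1,3-diene to hexatriene opening of bicyclo[4.4.0]deca-2,4-dienes to cyclodeca-1,3,5-trienes, the same process as the provitamin D to previtamin D conversion. No ring is closed by bond formation: the ten-membered carbocycle C1–C10 is set free by scission of the bond shared by rings A and B, so no closure mode applies. No stereocentre is formed; C2 and C7 become trigonal and C1, C8 and C10 are spectators. The only selectivity needed is the cis geometry of C4=C5, which is enforced because this bond was the diene single bond inside a six-membered ring; the sense of conrotation (H-2 expected inward, hence ring bonds trans about C2=C3 and cis about C6=C7) is erased in step 13. Low temperature and direct use of the cold solution should keep the thermally allowed disrotatory re-closure from competing.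

Step 13
Reactants: 18 ten-membered triene
Product: 19 ten-membered Z-ene-3,6-dione with allyl β-keto ester at C7
Conditions: Bu4NF (2.2 equiv), AcOH (2.5 equiv), THF, −78 °C, added to the cold photolysate; then −20 °C
Reagents that add atoms: none
Why: Fluoride cleavage of silyl enol ethers is much faster than that of alkyl silyl ethers; each cross-conjugated enolate is protonated by acetic acid at its α-carbon (C2 and C7), which should give the C3 and C6 ketones flanking the cis C4=C5 bond and removes the triene before it can cyclise (C7 is a β-keto ester centre of no fixed configuration).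

Step 14
Reactants: 19 ten-membered Z-ene-dione β-keto ester; 20 methyl bromoacetate
Product: 21 C7-alkylated β-keto ester (C7 bears CH2CO2Me and CO2allyl)
Conditions: K2CO3 (1.5 equiv), acetone, 0 °C to rt
Reagents that add atoms: none
Why: Acetoacetic-ester-type C-alkylation: carbonate deprotonates only the doubly activated C7–H and the soft enolate attacks the α-halo ester at carbon (SN2), which forms the C7–C11 bond; the configuration of the quaternary centre is immaterial.

Step 15
Reactants: 21 C7-alkylated β-keto ester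
Product: 22 γ-keto ester with C7–H (acetate arm cis to the C8 silyloxy group)
Conditions: Pd2(dba)3 (2.5 mol %), P(2-furyl)3 (10 mol %), HCO2H (3 equiv), iPr2NEt (2 equiv), THF, 0 °C to rt; taken on at once
Reagents that add atoms: none
Why: Palladium-catalysed deallylation and decarboxylation of the allyl β-keto ester with formate as hydride donor for the allyl group (Tsuji decarboxylation–hydrogenolysis): with H-8 eclipsing the enol double bond to avoid allylic 1,3-strain, the proton should reach C7 from the outer face, anti to the C8–C9 ring bond, which leaves the acetate arm cis to the C8 silyloxy group.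

Step 16
Reactants: 22 γ-keto ester
Product: 24 cis-fused 6,12-lactone with C3 carbinol, via hydroxy ester diol 23 (not isolated)
Conditions: NaBH4 (2.5 equiv), CeCl3·7H2O (2.2 equiv), MeOH, −78 to −40 °C; then PPTS (0.1 equiv), CH2Cl2, rt
Reagents that add atoms: none
Why: Luche 1,2-reduction of both enone carbonyls followed by acid-catalysed lactonisation of the γ-hydroxy ester: hydride should attack C6 from the outer face, anti to the C7–C8 ring bond and past H-7 (Felkin–Anh), so O6 ends cis to the C7 arm and closes the cis-fused γ-lactone by 5-exo-trig acyl substitution; the C3 carbinol centre is removed in step 18.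

Step 17
Reactants: 24 cis-fused lactone with C3 carbinol
Product: 27 α-methylene lactone with C3 carbinol, via Mannich base 25 (not isolated), via trimethylammonium iodide 26 (not isolated)
Conditions: LiN(iPr)2 (3.2 equiv), THF, −78 °C; [Me2N=CH2]I (3 equiv), −78 to 0 °C; then MeI, MeOH, rt; then aq. NaHCO3, CH2Cl2, rt
Reagents that add atoms: Eschenmoser's salt, C=[N+](C)C.[I-]
Why: α-Methylenation of a lactone by the Mannich route: the lithium enolate is aminomethylated, and quaternisation followed by base-induced β-elimination of trimethylamine gives the exocyclic alkene; C7 is not enolisable and is untouched.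

Step 18
Reactants: 27 α-methylene lactone with C3 carbinol
Product: 28 α-methylene lactone C3 enone
Conditions: Dess–Martin periodinane (1.5 equiv), NaHCO3, CH2Cl2, 0 °C to rt
Reagents that add atoms: none
Why: Dess–Martin oxidation of the only free hydroxyl, the allylic C3 carbinol, restores the enone under buffered, non-basic conditions that spare the α-methylene lactone and the silyl ethers.

Step 19
Reactants: 28 α-methylene lactone C3 enone
Product: 29 C8 alcohol
Conditions: PPTS (0.2 equiv), MeOH–CH2Cl2 (1:1), 0 °C
Reagents that add atoms: none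
Why: Acid-catalysed methanolysis of silyl ethers is governed by sterics: the secondary TES ether at C8 should be cleaved well before the TBS ethers and the hindered tertiary TES ether.

Step 20
Reactants: 29 C8 alcohol; 30 (R)-2-methylbutanoic acid
Product: 31 C8 (R)-2-methylbutanoate (fully silylated target)
Conditions: DCC (1.5 equiv), DMAP (0.2 equiv), CH2Cl2, 0 °C
Reagents that add atoms: none
Why: Steglich esterification (carbodiimide activation with DMAP as acyl-transfer catalyst) of the only free hydroxyl; the acid brings its stereocentre unchanged, low temperature limiting α-epimerisation.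

Step 21
Reactants: 31 C8 (R)-2-methylbutanoate
Product: 32 CNP0263726.1
Conditions: HF·pyridine, pyridine, THF, 0 °C to rt
Reagents that add atoms: none
Why: Fluoride-mediated desilylation with buffered HF·pyridine should remove the three remaining silyl ethers under mildly acidic conditions that the α-methylene lactone, the β-hydroxy ketone and the ester tolerate.

**Compound list**

1 | dimethyl 2,5-dihydroxyterephthalate | COC(=O)c1cc(O)c(cc1O)C(=O)OC | starting material
2 | 2,5-dihydroxy-4-(methoxycarbonyl)benzoic acid | COC(=O)c1cc(O)c(cc1O)C(=O)O | intermediate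
3 | 2,5-dihydroxy-4-(hydroxymethyl)benzoic acid | OCc1cc(O)c(cc1O)C(=O)O | intermediate
4 | allyl 2,5-dihydroxy-4-(hydroxymethyl)benzoate | OCc1cc(O)c(cc1O)C(=O)OCC=C | intermediate
5 | allyl 2,5-bis(tert-butyldimethylsilyloxy)-4-[(tert-butyldimethylsilyloxy)methyl]benzoate | CC(C)(C)[Si](C)(C)OCc1cc(O[Si](C)(C)C(C)(C)C)c(cc1O[Si](C)(C)C(C)(C)C)C(=O)OCC=C | intermediate
6 | allyl 4-[(tert-butyldimethylsilyloxy)methyl]-2,5-dihydroxybenzoate | CC(C)(C)[Si](C)(C)OCc1cc(O)c(cc1O)C(=O)OCC=C | intermediate
7 | 1-(tert-butyldimethylsilyloxy)propan-2-one | CC(=O)CO[Si](C)(C)C(C)(C)C | starting material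
8 | lithium 3-(tert-butyldimethylsilyloxy)prop-1-en-2-olate | [Li+].C=C([O-])CO[Si](C)(C)C(C)(C)C | intermediate
9 | lithium (Z)-4-(tert-butyldimethylsilyloxy)-3-oxobut-1-en-1-olate | [Li+].[O-]/C=C\C(=O)CO[Si](C)(C)C(C)(C)C | intermediate
10 | (E)-1-(tert-butyldimethylsilyloxy)-4-(triethylsilyloxy)but-3-en-2-one | CC[Si](CC)(CC)O/C=C/C(=O)CO[Si](C)(C)C(C)(C)C | intermediate
11 | (1Z,3E)-1-(tert-butyldimethylsilyloxy)-4-(triethylsilyloxy)-2-(trimethylsilyloxy)buta-1,3-diene (diene C1, C2, C3, C4 = C1, C10, C9, C8) | CC[Si](CC)(CC)O/C=C/C(O[Si](C)(C)C)=C/O[Si](C)(C)C(C)(C)C | intermediate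
12 | allyl 4-[(tert-butyldimethylsilyloxy)methyl]-3,6-dioxocyclohexa-1,4-diene-1-carboxylate (quinone; ring carbons = C7, C2, C3, C4, C5, C6) | C=CCOC(=O)C1=CC(=O)C(CO[Si](C)(C)C(C)(C)C)=CC1=O | intermediate
13 | cis-fused Diels–Alder adduct: ring A C1(OTBS)–C10(OTMS)=C9–C8(OTES) with C2 and C7; ring B C3(=O)–C4(CH2OTBS)=C5–C6(=O); allyl ester on C7; O-1 and O-8 cis to each other and anti to H-2 and to the ester | C1=C(O[Si](C)(C)C)[C@H](O[Si](C)(C)C(C)(C)C)[C@@H]2C(=O)C(CO[Si](C)(C)C(C)(C)C)=CC(=O)[C@]2(C(=O)OCC=C)[C@@H]1O[Si](CC)(CC)CC | intermediate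
14 | as 13 with ring B as the 3,6-bis(tert-butyldimethylsilyloxy)-3,5-diene (C3=C4, C5=C6) | C1=C(O[Si](C)(C)C)[C@H](O[Si](C)(C)C(C)(C)C)[C@@H]2C(O[Si](C)(C)C(C)(C)C)=C(CO[Si](C)(C)C(C)(C)C)C=C(O[Si](C)(C)C(C)(C)C)[C@]2(C(=O)OCC=C)[C@@H]1O[Si](CC)(CC)CC | intermediate
15 | as 14 with a C10 ketone (C9 is CH2) | C1C(=O)[C@H](O[Si](C)(C)C(C)(C)C)[C@@H]2C(O[Si](C)(C)C(C)(C)C)=C(CO[Si](C)(C)C(C)(C)C)C=C(O[Si](C)(C)C(C)(C)C)[C@]2(C(=O)OCC=C)[C@@H]1O[Si](CC)(CC)CC | intermediate
16 | as 15 with C10 bearing methyl and hydroxyl, the hydroxyl cis to O-1 and O-8 | C1[C@](C)(O)[C@H](O[Si](C)(C)C(C)(C)C)[C@@H]2C(O[Si](C)(C)C(C)(C)C)=C(CO[Si](C)(C)C(C)(C)C)C=C(O[Si](C)(C)C(C)(C)C)[C@]2(C(=O)OCC=C)[C@@H]1O[Si](CC)(CC)CC | intermediate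
17 | C10 triethylsilyl ether of 16: cis-fused bicyclic 3,6-bis(silyloxy)-3,5-diene with allyl ester on C7, 1-OTBS, 8-OTES, 10-OTES, 15-OTBS | C1[C@](C)(O[Si](CC)(CC)CC)[C@H](O[Si](C)(C)C(C)(C)C)[C@@H]2C(O[Si](C)(C)C(C)(C)C)=C(CO[Si](C)(C)C(C)(C)C)C=C(O[Si](C)(C)C(C)(C)C)[C@]2(C(=O)OCC=C)[C@@H]1O[Si](CC)(CC)CC | intermediate
18 | ten-membered triene (ring C1–C10): C2=C3 (ring bonds trans), C4=C5 (cis), C6=C7 (cis); OTBS on C3 and C6; allyl ester on C7; C1, C8, C10 as in 17 | C1[C@](C)(O[Si](CC)(CC)CC)[C@H](O[Si](C)(C)C(C)(C)C)/C=C(O[Si](C)(C)C(C)(C)C)/C(CO[Si](C)(C)C(C)(C)C)=C\C(O[Si](C)(C)C(C)(C)C)=C(C(=O)OCC=C)/[C@@H]1O[Si](CC)(CC)CC | intermediate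
19 | ten-membered (4Z)-ene-3,6-dione: allyl ester on C7 (C7 epimers and enol), 1-OTBS, 8-OTES, 10-methyl-10-OTES, 15-OTBS | C1[C@](C)(O[Si](CC)(CC)CC)[C@H](O[Si](C)(C)C(C)(C)C)CC(=O)/C(CO[Si](C)(C)C(C)(C)C)=C\C(=O)C(C(=O)OCC=C)[C@@H]1O[Si](CC)(CC)CC | intermediate
20 | methyl bromoacetate | COC(=O)CBr | starting material
21 | as 19 with CH2CO2Me on C7 (quaternary, either configuration) | C1[C@](C)(O[Si](CC)(CC)CC)[C@H](O[Si](C)(C)C(C)(C)C)CC(=O)/C(CO[Si](C)(C)C(C)(C)C)=C\C(=O)C(CC(=O)OC)(C(=O)OCC=C)[C@@H]1O[Si](CC)(CC)CC | intermediate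
22 | ten-membered (4Z)-ene-3,6-dione with C7–H and CH2CO2Me on C7, cis to O-8 (C7 as in the target) | C1[C@](C)(O[Si](CC)(CC)CC)[C@H](O[Si](C)(C)C(C)(C)C)CC(=O)/C(CO[Si](C)(C)C(C)(C)C)=C\C(=O)[C@H](CC(=O)OC)[C@@H]1O[Si](CC)(CC)CC | intermediate
23 | 3,6-diol of 22 (C3 either configuration; O-6 cis to the C7 arm), methyl ester | COC(=O)C[C@H]1[C@@H](O)/C=C(/CO[Si](C)(C)C(C)(C)C)C(O)C[C@@H](O[Si](C)(C)C(C)(C)C)[C@@](C)(O[Si](CC)(CC)CC)C[C@H]1O[Si](CC)(CC)CC | intermediate
24 | cis-fused 6,12-lactone (C11 is CH2) with 3-OH, 1-OTBS, 8-OTES, 10-OTES, 15-OTBS, (4Z) | C1C(=O)O[C@H]2/C=C(/CO[Si](C)(C)C(C)(C)C)C(O)C[C@@H](O[Si](C)(C)C(C)(C)C)[C@@](C)(O[Si](CC)(CC)CC)C[C@@H](O[Si](CC)(CC)CC)[C@@H]12 | intermediate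
25 | 11-(dimethylaminomethyl) derivative of 24 | CN(C)CC1C(=O)O[C@H]2/C=C(/CO[Si](C)(C)C(C)(C)C)C(O)C[C@@H](O[Si](C)(C)C(C)(C)C)[C@@](C)(O[Si](CC)(CC)CC)C[C@@H](O[Si](CC)(CC)CC)[C@@H]12 | intermediate
26 | trimethylammonium iodide of 25 | C[N+](C)(C)CC1C(=O)O[C@H]2/C=C(/CO[Si](C)(C)C(C)(C)C)C(O)C[C@@H](O[Si](C)(C)C(C)(C)C)[C@@](C)(O[Si](CC)(CC)CC)C[C@@H](O[Si](CC)(CC)CC)[C@@H]12.[I-] | intermediate
27 | 11(13)-methylene lactone with 3-OH | C=C1C(=O)O[C@H]2/C=C(/CO[Si](C)(C)C(C)(C)C)C(O)C[C@@H](O[Si](C)(C)C(C)(C)C)[C@@](C)(O[Si](CC)(CC)CC)C[C@@H](O[Si](CC)(CC)CC)[C@@H]12 | intermediate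
28 | 3-ketone of 27 | C=C1C(=O)O[C@H]2/C=C(/CO[Si](C)(C)C(C)(C)C)C(=O)C[C@@H](O[Si](C)(C)C(C)(C)C)[C@@](C)(O[Si](CC)(CC)CC)C[C@@H](O[Si](CC)(CC)CC)[C@@H]12 | intermediate
29 | 8-alcohol (1-OTBS, 10-OTES, 15-OTBS retained) | C=C1C(=O)O[C@H]2/C=C(/CO[Si](C)(C)C(C)(C)C)C(=O)C[C@@H](O[Si](C)(C)C(C)(C)C)[C@@](C)(O[Si](CC)(CC)CC)C[C@@H](O)[C@@H]12 | intermediate
30 | (R)-2-methylbutanoic acid | CC[C@@H](C)C(=O)O | starting material
31 | 8-O-[(R)-2-methylbutanoyl] derivative of 29 | C=C1C(=O)O[C@H]2/C=C(/CO[Si](C)(C)C(C)(C)C)C(=O)C[C@@H](O[Si](C)(C)C(C)(C)C)[C@@](C)(O[Si](CC)(CC)CC)C[C@@H](OC(=O)[C@H](C)CC)[C@@H]12 | intermediate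
32 | CNP0263726.1: (1R,6S,7R,8R,10S)-1,10,15-trihydroxy-3-oxogermacra-4Z,11(13)-dien-6,12-olid-8-yl (R)-2-methylbutanoate | C=C1C(=O)O[C@H]2/C=C(/CO)C(=O)C[C@@H](O)[C@@](C)(O)C[C@@H](OC(=O)[C@H](C)CC)[C@@H]12 | target

**Step count and risks**

Total: 21 steps. Longest linear sequence: 19 steps (steps 1–4, then 7–21).

Steps most likely to fail:

Step 12 (ring opening). The irradiation may stall at a photostationary mixture, the opened triene may itself be excited and react further, or it may close again thermally before the enol ethers are cleaved. The fallback replaces accumulation of the triene by irreversible interception. It sets out from 17, which is irradiated at −40 °C in THF–methanol containing K2CO3. The C6 silyl ether of the opened form is a vinylogous silyl carbonate and should be methanolysed as it forms, whereas the ketone-derived enol ethers of 17 are inert to these conditions. This should give the ten-membered C6-keto ester that still carries the C2=C3 silyl enol ether F1, which can no longer cyclise. Buffered fluoride as in step 13 then cleaves the remaining enol ether, and the fallback rejoins the route at 19.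

Step 7 (cycloaddition). The uncatalysed reaction of the very electron-rich diene may outrun the catalysed one and erode the enantioselectivity, or the Lewis acid may degrade the diene. The fallback gives up asymmetric catalysis for resolution. It sets out from 6 and 11: the quinone is generated as before and combined with 11 without Lewis acid (CH2Cl2, −40 to 0 °C), which gives 13 together with the enantiomer of adduct 13 F2. The racemate is taken through steps 8 and 9, which adds the enantiomer of 14 F3 and the enantiomer of ketone 15 F4. The robust ketone is then resolved by preparative chromatography on a chiral stationary phase, and the fallback rejoins the route at 15.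

Step 15 (C7 protonation). The proton may be delivered to the wrong face of the C6 enolate, or the new centre may epimerise before the reduction. The fallback moves the control from the substrate to the catalyst. It sets out from 21, which is subjected to ligand-controlled decarboxylative protonation (Pd(OAc)2, the matching antipode of t-Bu-PHOX, HCO2H, 4 Å MS, dioxane, rt), a known enantioselective protonation of allyl β-keto esters. It rejoins the route at 22 and makes no new compound (F0).

**Further compounds**

F1 | step 12 | ten-membered C6 ketone with allyl ester on C7 and the C2=C3 tert-butyldimethylsilyl enol ether retained (cis C4=C5) | C1[C@](C)(O[Si](CC)(CC)CC)[C@H](O[Si](C)(C)C(C)(C)C)/C=C(O[Si](C)(C)C(C)(C)C)/C(CO[Si](C)(C)C(C)(C)C)=C\C(=O)C(C(=O)OCC=C)[C@@H]1O[Si](CC)(CC)CC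
F2 | step 7 | enantiomer of adduct 13 | C1=C(O[Si](C)(C)C)[C@@H](O[Si](C)(C)C(C)(C)C)[C@H]2C(=O)C(CO[Si](C)(C)C(C)(C)C)=CC(=O)[C@@]2(C(=O)OCC=C)[C@H]1O[Si](CC)(CC)CC
F3 | step 7 | enantiomer of 14 | C1=C(O[Si](C)(C)C)[C@@H](O[Si](C)(C)C(C)(C)C)[C@H]2C(O[Si](C)(C)C(C)(C)C)=C(CO[Si](C)(C)C(C)(C)C)C=C(O[Si](C)(C)C(C)(C)C)[C@@]2(C(=O)OCC=C)[C@H]1O[Si](CC)(CC)CC
F4 | step 7 | enantiomer of ketone 15 | C1C(=O)[C@@H](O[Si](C)(C)C(C)(C)C)[C@H]2C(O[Si](C)(C)C(C)(C)C)=C(CO[Si](C)(C)C(C)(C)C)C=C(O[Si](C)(C)C(C)(C)C)[C@@]2(C(=O)OCC=C)[C@H]1O[Si](CC)(CC)CC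
F0 | step 15 | none | none
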